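Ring A is closed last, by making the C2–C3 bond (labdane numbering). C3 (carbinol) and C19 (hydroxymethyl) sit on the quaternary C4 beside the C18 methyl, so both are traced back to the two ester groups of a methylmalonate on C5 of a finished ring B. In the key step a C2 alkylsamarium, made from a 2-iodoethyl arm on C10, attacks one of the two diastereotopic esters (intramolecular acyl substitution). One operation closes ring A as a trans-decalin, makes the C3 carbonyl and fixes the C4 quaternary centre with C19 axial, cis to the C20 methyl. The precursor is a monocyclic cyclohexane carrying the C8 methylene, a masked C11 aldehyde, the iodoethyl arm and the malonate.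

Key step: step 10

Remark: locants C1–C20 are those of the labdane skeleton (ring A = C1–C5 and C10; ring B = C5–C10; C17 = methylene carbon on C8; C18 = methyl and C19 = oxygen-bearing carbon on C4; C20 = methyl on C10; C11–C16 = side chain and lactone). 2-(Bromomethyl)prop-2-enoic acid is assumed to be a commercial starting material.

Step 1
Reactants: 1 dimethyl methylmalonate; 2 allyl bromide
Product: 3 dimethyl 2-methyl-2-(prop-2-enyl)propanedioate
Conditions: NaH, THF, 0 °C to rt
Reagents that add atoms: none
Why: malonic ester alkylation, in which the sodium enolate of 1 displaces bromide from 2 (SN2), assembles C4 with its methyl (C18), the two carboxyl carbons (future C3 and C19) and the arm that becomes C5 and C10; no stereocentre is formed.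

Step 2
Reactants: 3 dimethyl 2-methyl-2-(prop-2-enyl)propanedioate
Product: 5 dimethyl 2-methyl-2-(2-oxoethyl)propanedioate, via ozonide 4 (not isolated)
Conditions: O3, CH2Cl2, −78 °C; then Me2S, −78 °C to rt
Reagents that add atoms: ozone [O-][O+]=O
Why: ozonolysis with reductive work-up cleaves the terminal alkene to the aldehyde (future C10) without touching the esters.

Step 3
Reactants: 5 dimethyl 2-methyl-2-(2-oxoethyl)propanedioate; 6 methyl vinyl ketone
Product: 8 dimethyl 2-methyl-2-[(1S)-4-oxocyclohex-2-en-1-yl]propanedioate, via keto aldehyde 7 (not isolated)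
Conditions: (R)-α,α-diphenylprolinol trimethylsilyl ether (10 mol%), ethyl 3,4-dihydroxybenzoate (20 mol%), neat, 4 °C; then p-TsOH·H2O (20 mol%), toluene, 60 °C
Reagents that add atoms: none
Why: enamine-catalysed Michael addition followed by acid-promoted intramolecular aldol condensation (organocatalytic Robinson-type annulation) builds ring B; the E-enamine reacts on the face away from the diphenyl(silyloxy)methyl group, so the R catalyst should set C5 as drawn (S in 8).

Step 4
Reactants: 8 dimethyl 2-methyl-2-[(1S)-4-oxocyclohex-2-en-1-yl]propanedioate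
Product: 9 dimethyl 2-methyl-2-[(1S,2R)-2-methyl-4-(trimethylsilyloxy)cyclohex-3-en-1-yl]propanedioate
Conditions: MeMgBr, CuBr·SMe2 (10 mol%), TMSCl, HMPA, THF, −78 °C; Et3N
Reagents that add atoms: methylmagnesium bromide C[Mg]Br; chlorotrimethylsilane C[Si](C)(C)Cl
Why: copper-catalysed conjugate addition accelerated by TMSCl brings in the C20 methyl at C10 trans to the bulky malonyl group (a stereocentre that step 5 removes) and traps the enolate as the regiodefined silyl enol ether.

Step 5
Reactants: 9 silyl enol ether
Product: 10 dimethyl 2-methyl-2-[(1S)-2-methyl-4-oxocyclohex-2-en-1-yl]propanedioate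
Conditions: Pd(OAc)2 (1.05 equiv), MeCN, rt
Reagents that add atoms: none
Why: Saegusa–Ito oxidation, in which the palladium enolate from the silyl enol ether undergoes β-hydride elimination towards C10, gives the 3-methyl enone regiospecifically and leaves the γ stereocentre C5 untouched.

Step 6
Reactants: 10 3-methyl enone
Product: 11 dimethyl 2-[(1S,2R)-2-ethenyl-2-methyl-4-(trimethylsilyloxy)cyclohex-3-en-1-yl]-2-methylpropanedioate
Conditions: CH2=CHMgBr, CuBr·SMe2 (20 mol%), TMSCl, HMPA, THF, −78 to −40 °C; Et3N
Reagents that add atoms: vinylmagnesium bromide C=C[Mg]Br; chlorotrimethylsilane C[Si](C)(C)Cl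
Why: copper-catalysed conjugate addition with TMSCl activation creates the C10 quaternary centre, the vinyl group (C1=C2) entering anti to the C5 malonyl substituent as is general for 4-substituted cyclohexenones, which leaves the C20 methyl cis to that substituent.

Step 7
Reactants: 11 vinyl silyl enol ether
Product: 13 dimethyl 2-[(1S,2R,3R)-3-(dimethoxymethyl)-2-ethenyl-2-methyl-4-oxocyclohexyl]-2-methylpropanedioate, via C9-epimeric keto acetal 12 (not isolated)
Conditions: HC(OMe)3, BF3·OEt2, CH2Cl2, −78 °C; then K2CO3 (cat.), MeOH, 0 °C to rt
Reagents that add atoms: trimethyl orthoformate COC(OC)OC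
Why: Mukaiyama-type reaction of the silyl enol ether with the dimethoxycarbenium ion installs C11 at the aldehyde oxidation level on C9; attack anti to the pseudoaxial C20 methyl should first give the axial epimer 12, and mild base equilibration through the enolate moves the acetal to the equatorial site (cis to C20, trans to vinyl).

Step 8
Reactants: 13 keto acetal
Product: 14 dimethyl 2-[(1S,2R,3R)-3-(dimethoxymethyl)-2-ethenyl-2-methyl-4-methylidenecyclohexyl]-2-methylpropanedioate
Conditions: Zn dust, CH2Br2, TiCl4, THF, −40 to 5 °C (reagent prepared beforehand); then 13, CH2Cl2, rt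
Reagents that add atoms: dibromomethane BrCBr
Why: Takai–Lombardo methylenation with the non-basic zinc–titanium methylene reagent converts the hindered ketone into the C8 exocyclic methylene without epimerising C9 and without touching the esters or the acetal.

Step 9
Reactants: 14 diene diester
Product: 16 dimethyl 2-[(1S,2R,3R)-3-(dimethoxymethyl)-2-(2-iodoethyl)-2-methyl-4-methylidenecyclohexyl]-2-methylpropanedioate, via alkylzirconocene chloride 15 (not isolated)
Conditions: Cp2Zr(H)Cl, THF, rt; then I2, 0 °C
Reagents that add atoms: iodine [I][I]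
Why: hydrozirconation places zirconium on the terminal carbon of the monosubstituted vinyl group much faster than on the 1,1-disubstituted methylene, and iodinolysis of the carbon–zirconium bond gives the primary iodide at C2.

Step 10
Reactants: 16 iodo diester
Product: 17 methyl (1S,4aR,5R,8aS)-5-(dimethoxymethyl)-1,4a-dimethyl-6-methylidene-2-oxodecahydronaphthalene-1-carboxylate
Conditions: SmI2 (2.4 equiv), Fe(dbm)3 (2 mol%, dbm = dibenzoylmethanate), THF, −30 °C to rt; sat. aq. NH4Cl
Reagents that add atoms: none
Why: two single-electron transfers from divalent samarium (iron-catalysed) convert the carbon–iodine bond at C2 into a primary alkylsamarium (trivalent samarium), which adds to one ester carbonyl on C4, and collapse of the tetrahedral intermediate with loss of methoxide gives the C3 ketone. The closest known reaction type is the SmI2-promoted intramolecular nucleophilic acyl substitution of ω-iodo esters (a Barbier-type cyclo-acylation). Ring A closes in the 6-exo-trig mode through a chair transition state templated by ring B, whose C10 holds the methyl group axial and the C1–C2 arm equatorial, so the ring fusion is trans. The only new stereocentre, C4, is decided by which of the two diastereotopic esters is attacked: the ester left behind should take the axial site next to the C20 methyl, because placing the C18 methyl there would cost a syn-pentane methyl–methyl contact, so C19 should end axial (cis to C20) and C18 equatorial. The step needs this group selectivity and chemoselectivity for the carbon–iodine bond over the esters, the acetal and the 1,1-disubstituted alkene; the hindered neopentyl-type esters resist intermolecular attack, and the tether length makes the six-membered closure the only low-strain pathway.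

Step 11
Reactants: 17 bicyclic keto ester
Product: 18 (1R,2R,4aR,5R,8aS)-5-(dimethoxymethyl)-1-(hydroxymethyl)-1,4a-dimethyl-6-methylidenedecahydronaphthalen-2-ol
Conditions: LiAlH4, THF, 0 °C to reflux
Reagents that add atoms: none
Why: LiAlH4 reduces the ketone and the remaining ester in one operation; hydride is delivered to C3 along the axial trajectory on the face opposite the axial C19 group and the C20 methyl, as in 4,4-disubstituted 3-keto decalins, so the 3-hydroxyl should be equatorial and cis to C19.

Step 12
Reactants: 18 diol acetal
Product: 19 3,19-dihydroxy aldehyde (C11 formyl group on C9; labdane locants 3R,4R,5S,9R,10R)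
Conditions: AcOH/THF/H2O (3:1:1), 35 °C
Reagents that add atoms: water O
Why: mild acid-catalysed acetal hydrolysis unmasks the C11 aldehyde under conditions chosen to leave the exocyclic alkene in place, and C9 stays in its thermodynamically preferred equatorial configuration.

Step 13
Reactants: 20 2-(bromomethyl)prop-2-enoic acid; 21 prop-2-en-1-ol
Product: 22 prop-2-enyl 2-(bromomethyl)prop-2-enoate
Conditions: H2SO4 (cat.), toluene, reflux, Dean–Stark trap
Reagents that add atoms: none
Why: Fischer esterification with azeotropic removal of water gives the bifunctional allyl ester; no stereocentre is involved.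

Step 14
Reactants: 19 dihydroxy aldehyde; 22 prop-2-enyl 2-(bromomethyl)prop-2-enoate
Product: 23 prop-2-enyl (4R)-4-hydroxy-2-methylidene-4-(decalinyl)butanoate (triol ester; labdane locants 3R,4R,5S,9R,10R,11R)
Conditions: In powder, THF/H2O (1:1), rt
Reagents that add atoms: none
Why: Barbier-type indium-mediated 2-(alkoxycarbonyl)allylation of the aldehyde in aqueous medium tolerates the free diol, and by the Felkin–Anh model the allyl group adds anti to the quaternary C10 and past the C9 hydrogen, which should give the 11R carbinol.

Step 15
Reactants: 23 triol ester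
Product: 24 14-deoxy-11-hydroxyandrographolide
Conditions: second-generation Grubbs catalyst RuCl2(=CHPh)(H2IMes)(PCy3) (5 mol%), CH2Cl2, 40 °C
Reagents that add atoms: none
Why: ring-closing metathesis between the acrylate methylene and the allyl ester alkene closes the butenolide with loss of ethene, while the hindered C8 methylene does not take part and no stereocentre is affected.

Compound list
1 | dimethyl 2-methylpropanedioate (dimethyl methylmalonate) | COC(=O)C(C)C(=O)OC | starting material
2 | 3-bromoprop-1-ene (allyl bromide) | C=CCBr | starting material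
3 | dimethyl 2-methyl-2-(prop-2-enyl)propanedioate | C=CCC(C)(C(=O)OC)C(=O)OC | intermediate
4 | ozonide of 3: dimethyl 2-methyl-2-(1,2,4-trioxolan-3-ylmethyl)propanedioate | COC(=O)C(C)(CC1OCOO1)C(=O)OC | intermediate (not isolated)
5 | dimethyl 2-methyl-2-(2-oxoethyl)propanedioate | O=CCC(C)(C(=O)OC)C(=O)OC | intermediate
6 | but-3-en-2-one (methyl vinyl ketone) | C=CC(C)=O | starting material
7 | dimethyl 2-[(2R)-1,5-dioxohexan-2-yl]-2-methylpropanedioate | CC(=O)CC[C@@H](C=O)C(C)(C(=O)OC)C(=O)OC | intermediate (not isolated)
8 | dimethyl 2-methyl-2-[(1S)-4-oxocyclohex-2-en-1-yl]propanedioate | O=C1CC[C@H](C(C)(C(=O)OC)C(=O)OC)C=C1 | intermediate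
9 | dimethyl 2-methyl-2-[(1S,2R)-2-methyl-4-(trimethylsilyloxy)cyclohex-3-en-1-yl]propanedioate (methyl trans to the malonyl group) | C[Si](C)(C)OC=1CC[C@H](C(C)(C(=O)OC)C(=O)OC)[C@@H](C)C=1 | intermediate
10 | dimethyl 2-methyl-2-[(1S)-2-methyl-4-oxocyclohex-2-en-1-yl]propanedioate | O=C1CC[C@H](C(C)(C(=O)OC)C(=O)OC)C(C)=C1 | intermediate
11 | dimethyl 2-[(1S,2R)-2-ethenyl-2-methyl-4-(trimethylsilyloxy)cyclohex-3-en-1-yl]-2-methylpropanedioate (vinyl trans to the malonyl group) | C[Si](C)(C)OC=1CC[C@H](C(C)(C(=O)OC)C(=O)OC)[C@@](C)(C=C)C=1 | intermediate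
12 | dimethyl 2-[(1S,2R,3S)-3-(dimethoxymethyl)-2-ethenyl-2-methyl-4-oxocyclohexyl]-2-methylpropanedioate (acetal cis to vinyl) | O=C1CC[C@H](C(C)(C(=O)OC)C(=O)OC)[C@@](C)(C=C)[C@H]1C(OC)OC | intermediate (not isolated)
13 | dimethyl 2-[(1S,2R,3R)-3-(dimethoxymethyl)-2-ethenyl-2-methyl-4-oxocyclohexyl]-2-methylpropanedioate (acetal trans to vinyl) | O=C1CC[C@H](C(C)(C(=O)OC)C(=O)OC)[C@@](C)(C=C)[C@@H]1C(OC)OC | intermediate
14 | dimethyl 2-[(1S,2R,3R)-3-(dimethoxymethyl)-2-ethenyl-2-methyl-4-methylidenecyclohexyl]-2-methylpropanedioate | C=C1CC[C@H](C(C)(C(=O)OC)C(=O)OC)[C@@](C)(C=C)[C@@H]1C(OC)OC | intermediate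
15 | alkylzirconocene chloride from 14 (Cp2Zr(Cl) on C2 of the former vinyl group) | C=C1CC[C@H](C(C)(C(=O)OC)C(=O)OC)[C@@](C)(CC[Zr](Cl)(C2C=CC=C2)C2C=CC=C2)[C@@H]1C(OC)OC | intermediate (not isolated)
16 | dimethyl 2-[(1S,2R,3R)-3-(dimethoxymethyl)-2-(2-iodoethyl)-2-methyl-4-methylidenecyclohexyl]-2-methylpropanedioate | C=C1CC[C@H](C(C)(C(=O)OC)C(=O)OC)[C@@](C)(CCI)[C@@H]1C(OC)OC | intermediate
17 | methyl (1S,4aR,5R,8aS)-5-(dimethoxymethyl)-1,4a-dimethyl-6-methylidene-2-oxodecahydronaphthalene-1-carboxylate (trans-decalin; C3 ketone; C19 ester axial, cis to C20) | C=C1CC[C@@H]2[C@](C)(C(=O)OC)C(=O)CC[C@@]2(C)[C@@H]1C(OC)OC | intermediate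
18 | (1R,2R,4aR,5R,8aS)-5-(dimethoxymethyl)-1-(hydroxymethyl)-1,4a-dimethyl-6-methylidenedecahydronaphthalen-2-ol | C=C1CC[C@@H]2[C@](C)(CO)[C@H](O)CC[C@@]2(C)[C@@H]1C(OC)OC | intermediate
19 | trans-decalin aldehyde with equatorial 3-OH, axial 4-CH2OH, 4-methyl, 10-methyl, 8-methylidene and equatorial 9-CHO (labdane locants 3R,4R,5S,9R,10R) | C=C1CC[C@@H]2[C@](C)(CO)[C@H](O)CC[C@@]2(C)[C@@H]1C=O | intermediate
20 | 2-(bromomethyl)prop-2-enoic acid | OC(=O)C(=C)CBr | starting material
21 | prop-2-en-1-ol (allyl alcohol) | C=CCO | starting material
22 | prop-2-enyl 2-(bromomethyl)prop-2-enoate | C=CCOC(=O)C(=C)CBr | intermediate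
23 | prop-2-enyl (4R)-4-hydroxy-2-methylidene-4-(decalinyl)butanoate, the decalinyl group being that of 19 attached through C9 (labdane locants 3R,4R,5S,9R,10R,11R) | C=C1CC[C@@H]2[C@](C)(CO)[C@H](O)CC[C@@]2(C)[C@@H]1[C@H](O)CC(=C)C(=O)OCC=C | intermediate
24 | 14-deoxy-11-hydroxyandrographolide | C=C1CC[C@@H]2[C@](C)(CO)[C@H](O)CC[C@@]2(C)[C@@H]1[C@H](O)CC1=CCOC1=O | target

Total step count: 15. Longest linear sequence: 14 steps (steps 1–12, 14 and 15); step 13 is a one-step side branch.

Steps most likely to fail

Step 10. What may go wrong: incomplete discrimination between the two diastereotopic ester groups, which would erode the configuration at C4, or protonation of the alkylsamarium before it acylates (simple loss of iodine). The fallback sets out from iodo diester 16 and returns at diol 18. DIBAL-H (CH2Cl2, −78 to 0 °C) should reduce both esters without touching the carbon–iodine bond to give iodo diol F1. Dess–Martin periodinane (CH2Cl2, NaHCO3) should then give the 2-methylmalondialdehyde F2. CrCl2 with catalytic cobalt phthalocyanine (CoC32H16N8) in DMF should convert the iodide into an alkylchromium species (trivalent chromium) that adds to one formyl group, a Nozaki–Hiyama–Kishi-type closure of the same C2–C3 bond, giving hydroxy aldehyde F3. Here the spectator group on C4 is a formyl group, smaller than an ester, which should sharpen the preference for the axial site, and the chelated chair should place the new 3-hydroxyl equatorial. NaBH4 (MeOH, 0 °C) then reduces the remaining formyl group to give 18.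

Step 6. What may go wrong: failure of vinyl transfer to a β-carbon that is flanked by the methyl group and by the carbon carrying the fully substituted malonyl group (recovered enone or 1,2-addition). The fallback sets out from enone 10 and returns at keto acetal 13. A rod-shaped sp nucleophile replaces the vinyl group: (trimethylsilyl)ethynylzinc bromide (from the lithium acetylide and ZnBr2) with TBSOTf in Et2O/THF at −40 °C should give the conjugate alkynylation product as silyl enol ether F4, again anti to the malonyl group. HC(OMe)3/BF3·OEt2 followed by K2CO3/MeOH (which also equilibrates C9 and removes the alkynyl silyl group) should give ethynyl keto acetal F5. Semi-hydrogenation (H2, Pd/CaCO3 poisoned with Pb(OAc)2, quinoline, EtOAc) then gives 13.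

Step 14. What may go wrong: poor facial selectivity at C11 if Felkin–Anh control is weak in the aqueous indium-mediated addition, and premature lactonisation of the γ-hydroxy ester. The fallback sets out from bromide 22 (with aldehyde 19) and returns at 23. CuCl, KOtBu and B2pin2 (THF, rt) should convert 22 into allylboronate F6. Its addition to 19 through a closed six-membered transition state under a chiral BINOL-derived phosphoric acid (TRIP, 5 mol%, toluene, −30 °C; the enantiomer matched to the 11R product) moves the control of C11 from the substrate to the catalyst, under non-aqueous and only weakly acidic conditions.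

Further compounds
F1 | step 10 | 2-[(1S,2R,3R)-3-(dimethoxymethyl)-2-(2-iodoethyl)-2-methyl-4-methylidenecyclohexyl]-2-methylpropane-1,3-diol | C=C1CC[C@H](C(C)(CO)CO)[C@@](C)(CCI)[C@@H]1C(OC)OC
F2 | step 10 | 2-[(1S,2R,3R)-3-(dimethoxymethyl)-2-(2-iodoethyl)-2-methyl-4-methylidenecyclohexyl]-2-methylpropanedial | C=C1CC[C@H](C(C)(C=O)C=O)[C@@](C)(CCI)[C@@H]1C(OC)OC
F3 | step 10 | trans-decalin hydroxy aldehyde: 5-(dimethoxymethyl)-2-hydroxy-1,4a-dimethyl-6-methylidenedecahydronaphthalene-1-carbaldehyde (formyl axial, 2-hydroxyl equatorial) | C=C1CC[C@@H]2[C@](C)(C=O)[C@H](O)CC[C@@]2(C)[C@@H]1C(OC)OC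
F4 | step 6 | dimethyl 2-[(1S)-4-(tert-butyldimethylsilyloxy)-2-methyl-2-[(trimethylsilyl)ethynyl]cyclohex-3-en-1-yl]-2-methylpropanedioate (alkynyl trans to the malonyl group) | CC(C)(C)[Si](C)(C)OC=1CC[C@H](C(C)(C(=O)OC)C(=O)OC)[C@@](C)(C#C[Si](C)(C)C)C=1
F5 | step 6 | dimethyl 2-[3-(dimethoxymethyl)-2-ethynyl-2-methyl-4-oxocyclohexyl]-2-methylpropanedioate (configuration as in 13, ethynyl in place of ethenyl) | O=C1CC[C@H](C(C)(C(=O)OC)C(=O)OC)[C@@](C)(C#C)[C@@H]1C(OC)OC
F6 | step 14 | prop-2-enyl 2-[(4,4,5,5-tetramethyl-1,3,2-dioxaborolan-2-yl)methyl]prop-2-enoate | C=CCOC(=O)C(=C)CB1OC(C)(C)C(C)(C)O1
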